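**Retrosynthetic overview**
- Target ⇒ cut the C8 ester C–O bond: melitensin (15-OH masked as a TBS ether) plus (R)-3-silyloxy-2-methylpropanoic acid, made from the (R)-Roche ester, which supplies the side-chain stereocentre.
- Melitensin ⇒ cut C5–C10 by a retro-Cope ([3,3]-sigmatropic) step: the germacra-1(10),4-dienolide 11βH-dihydrosalonitenolide. C5 and C10 are set in the Cope step by the chair transition state under control of C6/C7.
- 11βH-Dihydrosalonitenolide ⇒ cnicin, which supplies C6, C7 and C8; conjugate reduction sets C11 and methanolysis removes the native side chain.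
- Ring order: the γ-lactone and the ten-membered carbocycle are bought in cnicin; the cyclohexane ring is formed once, by the Cope ring contraction; no ring is made afterwards.

Assumption: cnicin, the bitter principle of blessed thistle (Cnicus benedictus), is taken as a purchasable (not commodity-priced) chiral-pool compound with the (3aR,4S,11aR) core and a (3R) side chain; the target is read as melitensin 8-O-[(2R)-3-hydroxy-2-methylpropanoate], i.e. 5R,6R,7R,8S,10S,11S.

**Route**

Step 1
Reactants: 1 cnicin
Product: 3 11βH-dihydrosalonitenolide, via 11βH-dihydrocnicin 2 (not isolated)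
Conditions: NaBH4 (1.5 equiv), MeOH, 0 °C, 30 min; then K2CO3 (0.3 equiv), 0 °C → rt; aq. NH4Cl
Reagents that add atoms: none
Why: Conjugate reduction of the α-methylene-γ-lactone by borohydride, with protonation (and base equilibration) of the lactone enolate to the more stable 11S (11α-methyl, 11β-H) epimer, is followed by carbonate-catalysed transesterification with MeOH that frees the 8α-OH while the trans-fused γ-lactone stays closed.

Step 2
Reactants: 3 11βH-dihydrosalonitenolide
Product: 4 melitensin (8α,15-dihydroxy-11βH-elema-1,3-dien-6α,12-olide)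
Conditions: PhMe (degassed, BHT cat.), sealed tube, 200 °C, 3 h
Reagents that add atoms: none
Why: Thermal Cope rearrangement ([3,3]-sigmatropic) of the (E,E)-cyclodeca-1,5-diene through its crossed, chair-like transition state breaks C2–C3 and forms C5–C10, and the fixed C6/C7 centres of the trans-lactone dictate the trans-1,2-dialkenyl cyclohexane with 5α-H and 10β-methyl (5R,10S).

Step 3
Reactants: 4 melitensin
Product: 5 15-O-TBS-melitensin
Conditions: TBSCl (1.1 equiv), imidazole, CH2Cl2, 0 °C
Reagents that add atoms: tert-butyldimethylsilyl chloride (TBSCl), CC(C)(C)[Si](C)(C)Cl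
Why: Silyl ether formation is kinetically selective for the unhindered primary allylic 15-OH over the secondary 8-OH next to the lactone-bearing carbon.

Step 4
Reactants: 6 methyl (R)-3-hydroxy-2-methylpropanoate ((R)-Roche ester)
Product: 7 methyl (R)-3-[(tert-butyldimethylsilyl)oxy]-2-methylpropanoate
Conditions: TBSCl, imidazole, DMF, 0 °C → rt
Reagents that add atoms: tert-butyldimethylsilyl chloride (TBSCl), CC(C)(C)[Si](C)(C)Cl
Why: Standard silylation of a primary alcohol, which does not touch the purchased α-stereocentre.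

Step 5
Reactants: 7 methyl (R)-3-[(tert-butyldimethylsilyl)oxy]-2-methylpropanoate
Product: 8 (R)-3-[(tert-butyldimethylsilyl)oxy]-2-methylpropanoic acid
Conditions: LiOH·H2O, THF/H2O, 0 °C → rt; then 1 M HCl to pH 3–4, 0 °C
Reagents that add atoms: lithium hydroxide monohydrate (LiOH·H2O), [Li+].[OH-].O
Why: Ester saponification with LiOH at low temperature is mild enough to avoid α-epimerisation and β-elimination, and the primary TBS ether survives the base and the brief cold acidification.

Step 6
Reactants: 5 15-O-TBS-melitensin; 8 (R)-3-[(tert-butyldimethylsilyl)oxy]-2-methylpropanoic acid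
Product: 9 15-O-TBS-melitensin 8-O-[(2R)-3-(tert-butyldimethylsilyloxy)-2-methylpropanoate]
Conditions: DCC, DMAP (cat.), CH2Cl2, 0 °C → rt
Reagents that add atoms: none
Why: Steglich esterification acylates the equatorial 8α-OH with retention at C8 (the C8–O bond is not broken), and low temperature with catalytic DMAP keeps the α-methyl centre of the acid intact.

Step 7
Reactants: 9 15-O-TBS-melitensin 8-O-[(2R)-3-(tert-butyldimethylsilyloxy)-2-methylpropanoate]
Product: 10 target CNP0580343.1, melitensin 8-O-[(2R)-3-hydroxy-2-methylpropanoate]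
Conditions: HF·pyridine, pyridine/THF, 0 °C → rt
Reagents that add atoms: none
Why: Fluoride-driven desilylation removes both primary TBS ethers under buffered, weakly acidic conditions that leave the ester, the lactone and both 1,1-disubstituted/vinyl alkenes untouched and avoid acyl migration or β-elimination.

**Compound list**

1 | cnicin; 8α-[(3R)-3,4-dihydroxy-2-methylidenebutanoyloxy]-15-hydroxygermacra-1(10)E,4Z,11(13)-trien-6α,12-olide | C/C1=C\CC/C(CO)=C/[C@H]2OC(=O)C(=C)[C@@H]2[C@@H](OC(=O)C(=C)[C@@H](O)CO)C1 | starting material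
2 | 11βH-dihydrocnicin; (11S)-11,13-dihydrocnicin | C/C1=C\CC/C(CO)=C/[C@H]2OC(=O)[C@@H](C)[C@@H]2[C@@H](OC(=O)C(=C)[C@@H](O)CO)C1 | intermediate
3 | 11βH-dihydrosalonitenolide; (6R,7R,8S,11S)-8α,15-dihydroxygermacra-1(10)E,4Z-dien-6α,12-olide | C/C1=C\CC/C(CO)=C/[C@H]2OC(=O)[C@@H](C)[C@@H]2[C@@H](O)C1 | intermediate
4 | melitensin; (5R,6R,7R,8S,10S,11S)-8α,15-dihydroxy-11βH-elema-1,3-dien-6α,12-olide | C=C[C@]1(C)C[C@H](O)[C@@H]2[C@H](OC(=O)[C@H]2C)[C@H]1C(=C)CO | intermediate
5 | 15-O-TBS-melitensin | C=C[C@]1(C)C[C@H](O)[C@@H]2[C@H](OC(=O)[C@H]2C)[C@H]1C(=C)CO[Si](C)(C)C(C)(C)C | intermediate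
6 | methyl (R)-3-hydroxy-2-methylpropanoate ((R)-Roche ester) | COC(=O)[C@H](C)CO | starting material
7 | methyl (R)-3-[(tert-butyldimethylsilyl)oxy]-2-methylpropanoate | COC(=O)[C@H](C)CO[Si](C)(C)C(C)(C)C | intermediate
8 | (R)-3-[(tert-butyldimethylsilyl)oxy]-2-methylpropanoic acid | OC(=O)[C@H](C)CO[Si](C)(C)C(C)(C)C | intermediate
9 | 15-O-TBS-melitensin 8-O-[(2R)-3-(tert-butyldimethylsilyloxy)-2-methylpropanoate] | C=C[C@]1(C)C[C@H](OC(=O)[C@H](C)CO[Si](C)(C)C(C)(C)C)[C@@H]2[C@H](OC(=O)[C@H]2C)[C@H]1C(=C)CO[Si](C)(C)C(C)(C)C | intermediate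
10 | CNP0580343.1; melitensin 8-O-[(2R)-3-hydroxy-2-methylpropanoate] | C=C[C@]1(C)C[C@H](OC(=O)[C@H](C)CO)[C@@H]2[C@H](OC(=O)[C@H]2C)[C@H]1C(=C)CO | target

**Step count and risks**

Total step count: 7. Longest linear sequence: 5 steps (1 → 3 → 4 → 5 → 9 → 10); the acid 8 is made in a 2-step side branch.

The three steps most likely to fail:

Step 1 (one-pot reduction and deacylation). The hindered acrylate ester may cleave slowly, and longer exposure to methoxide on the flexible cyclodecadiene lactone risks lactone opening or relactonisation towards O8. The fallback sets out from 2, which is isolated after the NaBH4 stage, and comes back at 4. The order of events is changed: 2 is heated first (PhMe, BHT, 200 °C) so that the Cope rearrangement gives 8-O-[(3R)-3,4-dihydroxy-2-methylidenebutanoyl]melitensin F1. The side chain is then removed from this rigid, chair-locked elemanolide with NaOMe in MeOH at 0 °C, which gives 4 directly.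

Step 2 (Cope rearrangement). Germacranolide/elemanolide pairs can reach a thermal equilibrium, and the free diol may suffer at 200 °C; recovered 3 can be recycled, but conversion may stay incomplete. The fallback sets out from 3 and comes back at 4, and it changes the oxidation level at which the rearrangement is run. MnO2 in CH2Cl2 oxidises only the allylic 15-OH to give 15-oxo-11βH-dihydrosalonitenolide F2. Its formyl group sits at the 2-position of the 1,5-diene and stabilises the diyl-like transition state, so the Cope rearrangement should proceed at 80–110 °C in PhMe to give 15-oxomelitensin F3. Luche reduction (NaBH4, CeCl3·7H2O, MeOH, −40 °C) of the enal then returns 4.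

Step 6 (esterification). Slow acylation of the 8-OH of the elemanolide would give the activated acid time to epimerise at its α-carbon or to lose silanol by β-elimination. The fallback sets out from 3 and comes back at 9, and it moves the acylation ahead of the ring contraction. Monosilylation of 3 (TBSCl, imidazole, CH2Cl2, 0 °C) gives 15-O-TBS-11βH-dihydrosalonitenolide F4. Its 8α-OH, the position acylated in the natural germacranolide esters, is coupled with 8 (DCC, DMAP cat., 0 °C) to give 15-O-TBS-11βH-dihydrosalonitenolide 8-O-[(2R)-3-(tert-butyldimethylsilyloxy)-2-methylpropanoate] F5. Heating F5 (PhMe, 200 °C) then effects the Cope rearrangement, which is unimolecular and indifferent to the ester, and gives 9.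

**Further compounds**

F1 | step 1 | 8-O-[(3R)-3,4-dihydroxy-2-methylidenebutanoyl]melitensin | C=C[C@]1(C)C[C@H](OC(=O)C(=C)[C@@H](O)CO)[C@@H]2[C@H](OC(=O)[C@H]2C)[C@H]1C(=C)CO
F2 | step 2 | 15-oxo-11βH-dihydrosalonitenolide | C/C1=C\CC/C(C=O)=C/[C@H]2OC(=O)[C@@H](C)[C@@H]2[C@@H](O)C1
F3 | step 2 | 15-oxomelitensin | C=C[C@]1(C)C[C@H](O)[C@@H]2[C@H](OC(=O)[C@H]2C)[C@H]1C(=C)C=O
F4 | step 6 | 15-O-TBS-11βH-dihydrosalonitenolide | C/C1=C\CC/C(CO[Si](C)(C)C(C)(C)C)=C/[C@H]2OC(=O)[C@@H](C)[C@@H]2[C@@H](O)C1
F5 | step 6 | 15-O-TBS-11βH-dihydrosalonitenolide 8-O-[(2R)-3-(tert-butyldimethylsilyloxy)-2-methylpropanoate] | C/C1=C\CC/C(CO[Si](C)(C)C(C)(C)C)=C/[C@H]2OC(=O)[C@@H](C)[C@@H]2[C@@H](OC(=O)[C@H](C)CO[Si](C)(C)C(C)(C)C)C1
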